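**Retrosynthetic overview**
1. The C11–O ester bond is cut first: the target comes from (−)-drimenol 12 and bis-silylated caffeic acid 15 (made from caffeic acid 13).
2. Drimenol comes from α-face hydroboration of drima-7,9(11)-diene 10, which comes from methylenation of the C9 ketone 9 (11-nordrim-7-en-9-one).
3. Ketone 9 comes from the trans-fused ene-dione 5 by removal of the C6 oxygen (1,2-reduction, acetate, zinc); 5 comes from the cis adduct 3 by C5 epimerization and hydrogenation of ring A.
4. The feature used: ring B (C5–C10), with a carbonyl-bearing C9, the C7=C8 alkene carrying the C8 methyl, and the angular C10 methyl, is atom for atom 2,6-dimethyl-1,4-benzoquinone 1; C1–C4 with the C4 gem-dimethyl is 4-methylpenta-1,3-diene 2.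
5. Ring order: ring B is bought as 1; ring A is closed onto it in step 1 by a catalytic asymmetric Diels–Alder reaction that forms C1–C10 and C4–C5.

Key step: step 1

Drimane numbering is used throughout (C11 is the carbinol carbon on C9).

Assumption: the facial sense of the chiral catalyst is inferred by analogy from its acrylate and quinone additions, where the (R)-prolinol-derived oxazaborolidine is expected to give (10S)-3; if the adduct proves antipodal, the catalyst from (S)-α,α-diphenylprolinol is used and nothing else changes.

**Route**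

Step 1
Reactants: 1 2,6-dimethyl-1,4-benzoquinone; 2 4-methylpenta-1,3-diene
Product: 3 (5R,10S)-11-nordrima-2,7-diene-6,9-dione (cis-fused adduct)
Conditions: (R)-3,3-diphenyl-1-(2-methylphenyl)tetrahydro-1H,3H-pyrrolo[1,2-c][1,3,2]oxazaborole (20 mol%), AlBr3 (16 mol%), CH2Cl2, −78 to −40 °C, 2 (4 equiv) added slowly
Reagents that add atoms: none
Why: Proposed new method: AlBr3 on the oxazaborolidine nitrogen makes boron a strong chiral Lewis acid that binds the unflanked carbonyl of 1 (the future C6) with an α-C–H contact to the ring oxygen, so the methyl-bearing β-carbon (future C10) becomes the electrophilic site; the CH2 terminus of 2 bonds there first and the dimethylallyl cation–boron enolate pair then collapses, a stepwise, strongly asynchronous [4+2] that does not need the hindered s-cis diene in a concerted transition state. The closest known reactions are oxazaborolidinium-catalysed Diels–Alder additions of 1 and related quinones to simple dienes, and cation-type stepwise [4+2] additions of hindered dienes with a disubstituted terminus. Ring A closes by C1–C10 bond formation followed by six-membered enolate-to-allyl-cation closure at C4–C5 on the same face, which gives the cis fusion. C10 is set by the catalyst, whose phenyl group shields one face of the bound enone; C5 follows from the same-face closure and is corrected in step 2. The step needs orientation control, which is secured because the Lewis-acid polarization of the quinone and the cation stability of the diene point the same way, and it needs suppression of cationic oligomerization of 2, addressed by slow addition at low temperature.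

Step 2
Reactants: 3 (5R,10S)-11-nordrima-2,7-diene-6,9-dione
Product: 4 (5S,10S)-11-nordrima-2,7-diene-6,9-dione (trans-fused)
Conditions: DBU (0.2 equiv), toluene, 23 °C
Reagents that add atoms: none
Why: Base-mediated epimerization through the C5 enolate (the only enolizable position next to the C6 carbonyl; C10 is quaternary, so aromatization is impossible) should equilibrate the cis adduct towards the trans fusion, in which ring A is joined to ring B by two pseudo-equatorial bonds, so C5 is set under thermodynamic control and unchanged 3 is separated and recycled.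

Step 3
Reactants: 4 (5S,10S)-11-nordrima-2,7-diene-6,9-dione
Product: 5 (5S,10S)-11-nordrim-7-ene-6,9-dione
Conditions: H2 (1 atm), (Ph3P)3RhCl (5 mol%), toluene–EtOH, 23 °C
Reagents that add atoms: none
Why: Homogeneous hydrogenation with (Ph3P)3RhCl should saturate the unconjugated cis-disubstituted C2=C3 alkene while the trisubstituted, electron-poor C7=C8 alkene of the ene-dione and both carbonyls stay untouched; no stereocentre is formed.

Step 4
Reactants: 5 (5S,10S)-11-nordrim-7-ene-6,9-dione
Product: 6 (5S,6R,10S)-6-hydroxy-11-nordrim-7-en-9-one (6β-alcohol)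
Conditions: NaBH4 (1.0 equiv), CeCl3·7H2O, MeOH, −78 to −40 °C
Reagents that add atoms: none
Why: Luche 1,2-reduction should occur at the C6 carbonyl, flanked only by the C5 methine and the C7 vinyl hydrogen, in preference to the C9 carbonyl, shielded by the quaternary C10 and the C8 methyl; hydride enters from the α face opposite the axial C10 and C4 methyls to give the 6β-alcohol, a centre removed again in step 6.

Step 5
Reactants: 6 (5S,6R,10S)-6-hydroxy-11-nordrim-7-en-9-one
Product: 7 (5S,6R,10S)-6-acetoxy-11-nordrim-7-en-9-one
Conditions: Ac2O (3 equiv), DMAP (0.3 equiv), pyridine, 40 °C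
Reagents that add atoms: acetic anhydride, CC(=O)OC(C)=O
Why: DMAP-catalysed acylation converts the hindered pseudo-axial allylic alcohol into the acetate leaving group needed for the reductive cleavage; no stereocentre changes.

Step 6
Reactants: 7 (5S,6R,10S)-6-acetoxy-11-nordrim-7-en-9-one
Product: 9 (5S,10S)-11-nordrim-7-en-9-one, via 11-nordrim-6-en-9-one 8 (not isolated)
Conditions: Zn dust, AcOH, 23 °C; filter, concentrate; then DBU (1 equiv), CH2Cl2, 23 °C
Reagents that add atoms: none
Why: Zinc reduction of a γ-acetoxy enone (vinylogous α-acetoxy ketone cleavage) should expel acetate from C6 through the zinc dienolate, whose protonation at C8 gives the deconjugated ketone 8; DBU then returns the alkene to conjugation at C7=C8 without touching C5 or C10.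

Step 7
Reactants: 9 (5S,10S)-11-nordrim-7-en-9-one
Product: 10 (5S,10S)-drima-7,9(11)-diene
Conditions: Ph3PCH3Br (3 equiv), KOtBu (2.8 equiv), toluene, 90 °C
Reagents that add atoms: methyltriphenylphosphonium bromide, C[P+](c1ccccc1)(c1ccccc1)c1ccccc1.[Br-]
Why: Wittig methylenation with the ylide generated by KOtBu in hot toluene is the standard method for hindered ketones and should convert the C9 carbonyl into the exocyclic C9=C11 alkene; no stereocentre is formed.

Step 8
Reactants: 10 (5S,10S)-drima-7,9(11)-diene
Product: 12 (−)-drimenol, via 9-(drim-7-en-11-yl)-9-borabicyclo[3.3.1]nonane 11 (not isolated)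
Conditions: 9-borabicyclo[3.3.1]nonane (9-BBN, 1.5 equiv), THF, 0 to 40 °C; then NaOH (3 M), H2O2 (30%), 0 to 23 °C
Reagents that add atoms: 9-borabicyclo[3.3.1]nonane, B1C2CCCC1CCC2 (boron of 11); hydrogen peroxide, OO (oxygen of 12)
Why: Hydroboration–oxidation with the bulky borane should place boron on the terminal C11 of the 1,1-disubstituted alkene and leave the trisubstituted C7=C8 alkene alone; hydrogen is delivered to C9 from the α face opposite the axial C10 methyl, which sets 9S (9α-H, CH2OH β).

Step 9
Reactants: 13 caffeic acid
Product: 15 (E)-3,4-bis(tert-butyldimethylsilyloxy)cinnamic acid, via tris(tert-butyldimethylsilyl) caffeate 14 (not isolated)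
Conditions: tert-butyldimethylsilyl chloride (3.3 equiv), imidazole, DMF, 23 °C; then AcOH–THF–H2O, 23 °C
Reagents that add atoms: tert-butyldimethylsilyl chloride, CC(C)(C)[Si](C)(C)Cl
Why: Exhaustive silylation followed by selective hydrolysis of the labile silyl ester frees the acid and leaves the catechol masked against acylation and oxidation.

Step 10
Reactants: 12 (−)-drimenol; 15 (E)-3,4-bis(tert-butyldimethylsilyloxy)cinnamic acid
Product: 16 drim-7-en-11-yl (E)-3,4-bis(tert-butyldimethylsilyloxy)cinnamate
Conditions: N,N'-diisopropylcarbodiimide (1.3 equiv), DMAP (0.2 equiv), CH2Cl2, 0 to 23 °C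
Reagents that add atoms: none
Why: Steglich esterification (carbodiimide activation with DMAP as acyl-transfer catalyst) should acylate the primary C11 alcohol without affecting the C7=C8 alkene or the (E)-cinnamate geometry.

Step 11
Reactants: 16 drim-7-en-11-yl (E)-3,4-bis(tert-butyldimethylsilyloxy)cinnamate
Product: 17 CNP0265201.1 (drim-7-en-11-yl caffeate)
Conditions: Bu4NF (2.2 equiv), AcOH (2.5 equiv), THF, 0 °C
Reagents that add atoms: none
Why: Fluoride cleaves the two aryl silyl ethers quickly, and the acetic acid buffer keeps the freed catechol protonated so that the ester and the catechol are not exposed to base.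

**Compound list**
1 | 2,6-dimethyl-1,4-benzoquinone | CC1=CC(=O)C=C(C)C1=O | starting material
2 | 4-methylpenta-1,3-diene | C=CC=C(C)C | starting material
3 | (5R,10S)-11-nordrima-2,7-diene-6,9-dione, cis-fused; also (4aR,8aS)-2,5,5,8a-tetramethyl-4a,5,8,8a-tetrahydronaphthalene-1,4-dione | CC1=CC(=O)[C@@H]2C(C)(C)C=CC[C@]2(C)C1=O | intermediate
4 | (5S,10S)-11-nordrima-2,7-diene-6,9-dione, trans-fused | CC1=CC(=O)[C@H]2C(C)(C)C=CC[C@]2(C)C1=O | intermediate
5 | (5S,10S)-11-nordrim-7-ene-6,9-dione | CC1=CC(=O)[C@H]2C(C)(C)CCC[C@]2(C)C1=O | intermediate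
6 | (5S,6R,10S)-6-hydroxy-11-nordrim-7-en-9-one (6β-OH) | CC1=C[C@@H](O)[C@H]2C(C)(C)CCC[C@]2(C)C1=O | intermediate
7 | (5S,6R,10S)-6-acetoxy-11-nordrim-7-en-9-one | CC1=C[C@@H](OC(C)=O)[C@H]2C(C)(C)CCC[C@]2(C)C1=O | intermediate
8 | (5S,10S)-11-nordrim-6-en-9-one, C8 epimers | CC1C=C[C@H]2C(C)(C)CCC[C@]2(C)C1=O | intermediate
9 | (5S,10S)-11-nordrim-7-en-9-one | CC1=CC[C@H]2C(C)(C)CCC[C@]2(C)C1=O | intermediate
10 | (5S,10S)-drima-7,9(11)-diene | CC1=CC[C@H]2C(C)(C)CCC[C@]2(C)C1=C | intermediate
11 | 9-(drim-7-en-11-yl)-9-borabicyclo[3.3.1]nonane (9α-H, configuration as in 12) | CC1=CC[C@H]2C(C)(C)CCC[C@]2(C)[C@H]1CB1C2CCCC1CCC2 | intermediate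
12 | (−)-drimenol, (5S,9S,10S)-drim-7-en-11-ol | CC1=CC[C@H]2C(C)(C)CCC[C@]2(C)[C@H]1CO | intermediate
13 | caffeic acid | OC(=O)/C=C/c1ccc(O)c(O)c1 | starting material
14 | tert-butyldimethylsilyl (E)-3,4-bis(tert-butyldimethylsilyloxy)cinnamate | CC(C)(C)[Si](C)(C)OC(=O)/C=C/c1ccc(O[Si](C)(C)C(C)(C)C)c(O[Si](C)(C)C(C)(C)C)c1 | intermediate
15 | (E)-3,4-bis(tert-butyldimethylsilyloxy)cinnamic acid | OC(=O)/C=C/c1ccc(O[Si](C)(C)C(C)(C)C)c(O[Si](C)(C)C(C)(C)C)c1 | intermediate
16 | (5S,9S,10S)-drim-7-en-11-yl (E)-3,4-bis(tert-butyldimethylsilyloxy)cinnamate | CC1=CC[C@H]2C(C)(C)CCC[C@]2(C)[C@H]1COC(=O)/C=C/c1ccc(O[Si](C)(C)C(C)(C)C)c(O[Si](C)(C)C(C)(C)C)c1 | intermediate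
17 | CNP0265201.1, (5S,9S,10S)-drim-7-en-11-yl (E)-3-(3,4-dihydroxyphenyl)prop-2-enoate | CC1=CC[C@H]2C(C)(C)CCC[C@]2(C)[C@H]1COC(=O)/C=C/c1ccc(O)c(O)c1 | target

**Step count**
Total: 11 steps. Longest linear sequence: 10 steps (steps 1–8, 10, 11); step 9 is the side branch.

**Steps most likely to fail**

Step 1 (new method). What may go wrong: the cis-methyl diene fails to add and is consumed by Lewis-acid oligomerization, or the first-formed zwitterion loses a proton instead of closing ring A. The fallback sets out from 1 and comes back at 3. The diene is replaced by its 2-silyloxy analogue, 4-methyl-2-(triisopropylsilyloxy)penta-1,3-diene F1, made from 4-methylpent-3-en-2-one with LiN(iPr)2 and iPr3SiOTf (THF, −78 °C). 2-Silyloxydienes are established partners of quinones of this type under the same oxazaborolidine catalysis, and this gem-dimethyl silyloxydiene is an established partner of hindered 2-methyl enones under aluminium Lewis acids, reacting by Mukaiyama–Michael addition and ring closure. The orientation is unchanged because the enol ether CH2 is the nucleophilic terminus. The adduct, (5R,10S)-2-(triisopropylsilyloxy)-11-nordrima-2,7-diene-6,9-dione F2, is converted with CsF and PhNTf2 (DME, 23 °C) into (5R,10S)-2-(trifluoromethylsulfonyloxy)-11-nordrima-2,7-diene-6,9-dione F3. Reduction with Pd(OAc)2, PPh3, HCO2H and Bu3N (DMF, 60 °C) replaces the triflate by hydrogen and gives 3.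

Step 2. What may go wrong: with ring B a flat ene-dione, the equilibrium at C5 may not lie far enough on the trans side, so epimerization stalls at a mixture. The fallback sets out from 3 and comes back at 8, which the DBU stage of step 6 carries on to 9. Hydrogenation of 3 (H2, Pd/C, EtOAc) saturates both C2=C3 and C7=C8 and gives cis-fused (5R,10S)-11-nordrimane-6,9-dione F4. Equilibration with NaOMe in MeOH then acts on a ring B in which C7 and C8 are sp3, where the cis fusion would force the C4 carbon into an axial position facing the C7 hydrogen; this should give trans-fused (5S,10S)-11-nordrimane-6,9-dione F5 with an equatorial C8 methyl. Kinetic deprotonation at the C7 methylene (KN(SiMe3)2, THF, −78 °C; the C5 and C8 methines are more hindered) and trapping with PhNTf2 gives (5S,10S)-6-(trifluoromethylsulfonyloxy)-11-nordrim-6-en-9-one F6. Reduction with Pd(OAc)2, PPh3, HCO2H and Bu3N (DMF, 60 °C) gives 8.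

Step 4. What may go wrong: poor site selectivity, with hydride attacking the C9 carbonyl or adding in conjugate fashion to the ene-dione. The fallback sets out from 5 and comes back at 8. Reversible condensation with p-toluenesulfonylhydrazide (EtOH, catalytic AcOH, 50 °C) is far more sensitive than hydride attack to the quaternary C10 and the C8 methyl that flank C9, and should give the C6 tosylhydrazone, (5S,10S)-6-(p-toluenesulfonylhydrazono)-11-nordrim-7-en-9-one F7. Reduction with catecholborane (CHCl3, 0 °C) and warming with NaOAc·3H2O expels sulfinate to give the allylic diazene, 6-diazenyl-11-nordrim-7-en-9-one F8. This loses nitrogen with transfer of hydrogen to C8 and shift of the alkene to C6=C7, which is 8; the DBU stage of step 6 then gives 9.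

Further compounds
F1 | step 1 | 4-methyl-2-(triisopropylsilyloxy)penta-1,3-diene | C=C(O[Si](C(C)C)(C(C)C)C(C)C)C=C(C)C
F2 | step 1 | (5R,10S)-2-(triisopropylsilyloxy)-11-nordrima-2,7-diene-6,9-dione | CC1=CC(=O)[C@@H]2C(C)(C)C=C(O[Si](C(C)C)(C(C)C)C(C)C)C[C@]2(C)C1=O
F3 | step 1 | (5R,10S)-2-(trifluoromethylsulfonyloxy)-11-nordrima-2,7-diene-6,9-dione | CC1=CC(=O)[C@@H]2C(C)(C)C=C(OS(=O)(=O)C(F)(F)F)C[C@]2(C)C1=O
F4 | step 2 | (5R,10S)-11-nordrimane-6,9-dione, cis-fused, C8 epimers | CC1CC(=O)[C@@H]2C(C)(C)CCC[C@]2(C)C1=O
F5 | step 2 | (5S,10S)-11-nordrimane-6,9-dione, trans-fused, C8 methyl equatorial | CC1CC(=O)[C@H]2C(C)(C)CCC[C@]2(C)C1=O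
F6 | step 2 | (5S,10S)-6-(trifluoromethylsulfonyloxy)-11-nordrim-6-en-9-one | CC1C=C(OS(=O)(=O)C(F)(F)F)[C@H]2C(C)(C)CCC[C@]2(C)C1=O
F7 | step 4 | (5S,10S)-6-(p-toluenesulfonylhydrazono)-11-nordrim-7-en-9-one | CC1=CC(=NNS(=O)(=O)c2ccc(C)cc2)[C@H]2C(C)(C)CCC[C@]2(C)C1=O
F8 | step 4 | (5S,10S)-6-diazenyl-11-nordrim-7-en-9-one, C6 epimers | CC1=CC(N=N)[C@H]2C(C)(C)CCC[C@]2(C)C1=O
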